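The easy step is the ring closure: I take Q → D as first order, so it removes a fixed fraction of Q per minute, while the path to E removes a fraction that grows with [Q].

| flask | Q | remark | time |
|---|---|---|---|
| west | 0.039 M | run made earlier |  |
| north-east | 0.94 M | run made earlier |  |
| theta | 0.030 M |  | 6.0 min |
| delta | 0.080 M |  | 6.0 min |
| gamma | 0.25 M |  | 6.0 min |
| zeta | 0.80 M |  | 6.0 min |

| run | time / min | D / % | E / % |
|---|---|---|---|
| west | 0.500 | 13.5 | 21.0 |
| west | 1.00 | 19.5 | 29.6 |
| west | 2.50 | 23.5 | 36.2 |
| west | 6.00 | 18.5 | 35.6 |
| north-east | 1.50 | 3.4 | 33.9 |
| north-east | 3.00 | 1.2 | 31.4 |
| north-east | 5.00 | 0.4 | 30.6 |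
| north-east | 6.00 | 0 | 29.8 |

(scatter of a reading: 1 percentage point)

- in percentages every species weighs as the Q in it: one E counts as two
- in percentages every species weighs as the Q in it: one Z counts as three
- the numbers in the tables scatter with a standard deviation of 1 percentage point
- steps under discussion: Q <-> D; 2 Q -> E; Q + E -> Z
- "hardly changes" means that all values lie within two and a half points (for a concentration: within two and a half percent of the largest)

- share of D in all that became D or E or Z for theta, delta, gamma, zeta, in this order
- the course of these numbers from the first flask to the last (falls all the way / rises all the way / rises, then falls / hardly changes / falls, then rises)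

Percentages count the Q inside each species, so early E over early D reads the ratio of the two paths. In the west run at 0.500 min that reading is 1.56. If I neglect Z and the return of D this early, [Q] has averaged about 82.8% of the charge. The paths would therefore be equal at a crossover [Q]* of 0.0207 M, a reading with the scatter in it.

The number I carry is the selectivity factor N = [Q]/[Q]*, the rate at which Q goes towards E over the forward rate at which it goes to D. At the start it is 1.45 in theta, 3.86 in delta, 12.1 in gamma and 38.6 in zeta. It rises from flask to flask, so I expect the row to fall all the way.

One number gives me that order but no values. N falls with [Q] during a run, and in the west run D drops from 23.5% at 2.50 min to 18.5% at 6.00 min while E reads 36.2% and 35.6%.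

The forecast gives 27%, 12%, 4.7% and 0.5%, a course that falls all the way, and says: “The first-order ring closure loses to the bimolecular steps as concentration rises”.

The flask gives 25.7%, 11.6%, 3.69% and 0.864%, so the row falls all the way.

Q ⇌ D (K = 0.846, k = 0.00591 /s); 2 Q → E (k = 0.154 /M/s); Q + E → Z (k = 0.150 /M/s) In theta the forward path to D is slower than the path to E at the start, at a ratio of 1.6, but faster at 6.00 min, at a ratio of 0.31, with Q at 20% of the charge. My N for theta times that remainder gives 0.287. In zeta the same product is 0.120, with Q at 0.31% and D at 0.861% at 6.00 min.

The readings are calculated for substances that don't exist, noise included.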